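Read the runs in concentration.

| flask | solid substrate | remark | time |
|---|---|---|---|
| ochre | 0.011 M | run made earlier |  |
| green | 0.024 M | run made earlier |  |
| flask | 0.016 M |  | 2.5 min |

- ochre (time / s: target / %): 10.0: 3; 15.0: 2; 25.0: 10; 40.0: 11; 80.0: 18; 120: 15
- green (time / s: target / %): 20.0: 3; 40.0: 5; 60.0: 6; 80.0: 11; 90.0: 11; 120: 16

(scatter of a reading: 1.5 percentage points)

- as a solid, counted per litre of solution: solid substrate
- the numbers in the tables scatter with a standard deviation of 1.5 percentage points
- at the start none of the solid substrate is in solution
- a reading or a percentage of target counts all its forms, free or not

- amount of target in percent of the solid substrate charged, at 15 s, 50 s and 2.5 min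

In the ochre table, 11% of 0.011 M at 40.0 s is a gain of 0.0302 mM/s. In the green table, 16% of 0.024 M at 120 s is a gain of 0.0320 mM/s. The green charge is twice the ochre charge, yet the two gains are about equal. So the feed g, the target gained per litre and second, is taken as their mean, 0.0311 mM/s, for a charge c at or between those of these two runs.

The ochre column then stops rising, with 18% at 80.0 s and 15% at 120 s. Given a scatter of 1.5 percentage points, these two readings are read as one ceiling f of 16.5% of the charge. The green column shows no such stop.

In this reckoning the percentage therefore follows two lines, the rising g·t/c and the flat f. They meet at the crossing time t×, the ceiling times the charge divided by the feed, which for this flask is 84.8 s.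

In this flask, 15 s and 50 s lie before the crossing, so this reckoning gives 2.92% and 9.73%. The time 2.5 min lies beyond it, so the reckoning gives the ceiling, 16.5%.

The forecast, for which “the rate does not depend on the charge”, gives 2.8%, 9% and 16.5%, lower than this reckoning at 50 s.

The flask gives 3.15%, 9.61% and 15.6%.

    solid substrate ⇌ starting material, rate k1*(cs1 - [starting material]) while solid is left; crystals form when [starting material] > cs1 (solubility = 5.30 mM, k = 0.0380 /s)
    starting material + target ⇌ idle adduct, settled at all times (K = 120 /M)
    starting material ⇌ third isomer (K = 19.0, k = 4.90 /s)
    starting material ⇌ isomer of the product (K = 2.30, k = 1.50 /s)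
    starting material ⇌ target (K = 3.90, k = 3.30 /s)

In the flask, solid substrate stood at 10.9% at 1.25 min and 0% at 2.50 min, and the reckoned t× lies between those times; for the green run the same crossing comes to 127 s, past its last reading at 120 s. While solid substrate was there in the flask, its dissolving, here the rate-limiting step, ran with half of its turnover up to 2.5 min done by 0.685 min, and starting material and free target, by their own step alone and both ways together, relaxed with a half-life of 0.167 s, far shorter than that time. With the solid at 0%, target in the flask, its bound form counted, stood at 15.6% at 2.50 min and 15.6% at 25.0 min.

The numbers in the tables are simulated from invented constants; scatter was added.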